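**Retrosynthetic overview**
1. Target 28 ⇐ desilylation and equatorial MeCeCl2 addition (C-10 carbinol) from ring B ketone 26.
2. Key step: rings A and B are closed together, last, by a Me3SiOTf epoxide-opening oxa/carbacyclization cascade of the (3S,6S,7S)-diepoxy (Z)-enol silane 25 that already carries rings C and D, instead of joining two finished bicycles.
3. 25 ⇐ one-step union at C-12/C-13: Cu-catalysed conjugate addition of the ring C/D CH2MgCl reagent 24 (from 16) to diepoxy vinyl ketone 23 with Me3SiCl trapping.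
4. 16 ⇐ ring D first from (S)-linalool (RCM, directed epoxidation, trans opening by LiCMe2CN, methylenation, hydroboration/Suzuki), then ring C by RCM, then C-13/C-14 by diene hydroboration.
5. 23 ⇐ geranyl bromide + Weinreb acetamide, double ent-Shi epoxidation, CH2=CHMgBr. Ring order: D, C, then A + B together.

Atom labels (squalene-type): ring A (oxepane) O, C-2 to C-7; ring B C-6 to C-11; bridge C-12, C-13; ring C C-14 to C-18, C-22, C-23; ring D C-18 to C-22.

Assumption: (S)-(+)-linalool of high ee and the L-fructose-derived (ent-)Shi ketone are taken as commercially available.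

**Route**

Step 1
Reactants: 1 (S)-(+)-linalool
Product: 2 (S)-1-methylcyclopent-2-en-1-ol
Conditions: second-generation Grubbs catalyst RuCl2(=CHPh)(PCy3)(H2IMes) (0.5 mol %), CH2Cl2, 40 °C
Reagents that add atoms: none
Why: Ring-closing olefin metathesis joins C-18 to C-22 and expels isobutene, leaving the chiral-pool carbinol centre C-19 untouched.

Step 2
Reactants: 2 (S)-1-methylcyclopent-2-en-1-ol
Product: 3 (1S,2R,3R)-2,3-epoxy-1-methylcyclopentan-1-ol (epoxide cis to OH)
Conditions: VO(acac)2 (2 mol %), t-BuOOH, CH2Cl2, 0 °C to rt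
Reagents that add atoms: tert-butyl hydroperoxide CC(C)(C)OO
Why: Vanadium-catalysed hydroxyl-directed epoxidation of the cyclic allylic alcohol delivers the oxygen to the alkene face syn to the OH.

Step 3
Reactants: 3 (1S,2R,3R)-2,3-epoxy-1-methylcyclopentan-1-ol
Product: 4 2-[(1R,2R,3S)-2,3-dihydroxy-3-methylcyclopentyl]-2-methylpropanenitrile
Conditions: i-PrCN, LiN(iPr)2 (2.5 equiv each), THF, −78 °C; then 3, −78 to 50 °C; aq NH4Cl
Reagents that add atoms: 2-methylpropanenitrile CC(C)C#N
Why: SN2 epoxide opening by the nitrile-stabilised tertiary carbanion occurs with inversion at the ring carbon remote from the quaternary carbinol, which sets C-22 (CMe2CN arm trans to both hydroxyls) and builds quaternary C-23.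

Step 4
Reactants: 4 2-[(1R,2R,3S)-2,3-dihydroxy-3-methylcyclopentyl]-2-methylpropanenitrile
Product: 5 2-[(1R,3S)-3-hydroxy-3-methyl-2-oxocyclopentyl]-2-methylpropanenitrile
Conditions: IBX (1.5 equiv), EtOAc, 75 °C
Reagents that add atoms: none
Why: IBX oxidation converts the secondary alcohol of the vicinal diol into the α-ketol without C–C cleavage, and the neutral medium leaves the now epimerisable C-22 intact.

Step 5
Reactants: 5 2-[(1R,3S)-3-hydroxy-3-methyl-2-oxocyclopentyl]-2-methylpropanenitrile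
Product: 6 2-[(1R,3S)-3-hydroxy-3-methyl-2-methylidenecyclopentyl]-2-methylpropanenitrile
Conditions: Zn, CH2Br2, TiCl4, THF/CH2Cl2, 0 °C to rt
Reagents that add atoms: dibromomethane BrCBr
Why: Takai–Lombardo methylenation is non-basic, tolerates the free hydroxyl and nitrile, and installs C-17 on the hindered ketone without epimerising C-22.

Step 6
Reactants: 6 2-[(1R,3S)-3-hydroxy-3-methyl-2-methylidenecyclopentyl]-2-methylpropanenitrile
Product: 8 2-[(1S,2S,3S)-3-hydroxy-3-methyl-2-(prop-2-en-1-yl)cyclopentyl]-2-methylpropanenitrile, via B-alkyl-9-BBN adduct 7 (not isolated)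
Conditions: 9-BBN (2.5 equiv), THF, 65 °C; then Pd(dppf)Cl2 (5 mol %), aq K3PO4, CH2=CHBr, DMF, 50 °C
Reagents that add atoms: 9-borabicyclo[3.3.1]nonane B1C2CCCC1CCC2 (stays only in 7); vinyl bromide C=CBr
Why: Hydroboration followed by B-alkyl Suzuki–Miyaura coupling; 9-BBN approaches the exocyclic alkene anti to the methyl and CMe2CN groups, so H-18 ends cis to the OH and the new allyl arm cis to the nitrile arm.

Step 7
Reactants: 8 2-[(1S,2S,3S)-3-hydroxy-3-methyl-2-(prop-2-en-1-yl)cyclopentyl]-2-methylpropanenitrile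
Product: 10 2,4-dimethyl-4-[(1S,2S,3S)-3-hydroxy-3-methyl-2-(prop-2-en-1-yl)cyclopentyl]pent-1-en-3-one, via N-H ketimine 9 (not isolated)
Conditions: 2-bromopropene, t-BuLi, Et2O, −78 °C (3.5 equiv isopropenyllithium); then 8, −78 to 0 °C; then 1 M aq HCl, THF, rt
Reagents that add atoms: 2-bromopropene CC(Br)=C; water O
Why: Organolithium addition to the non-enolisable nitrile stops at the N-lithio ketimine, which is hydrolysed to the isopropenyl ketone (C-14, C-15); no stereocentre is involved.

Step 8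
Reactants: 10 2,4-dimethyl-4-[(1S,2S,3S)-3-hydroxy-3-methyl-2-(prop-2-en-1-yl)cyclopentyl]pent-1-en-3-one
Product: 11 cis-fused 1-hydroxy-1,4,4,6-tetramethyl-2,3,3a,4,8,8a-hexahydroazulen-5(1H)-one (OH syn to H-3a and H-8a; rings C and D)
Conditions: second-generation Hoveyda–Grubbs catalyst RuCl2(=CH-C6H4-2-OiPr)(H2IMes) (5 mol %), toluene (0.005 M), 80 °C
Reagents that add atoms: none
Why: Ring-closing metathesis of the allyl group and the isopropenyl ketone forms the trisubstituted C-15=C-16 bond and closes ring C, the cis arms and the gem-dimethyl group favouring the cis-fused seven-membered ring.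

Step 9
Reactants: 11 cis-fused hydroxy enone
Product: 12 triethylsilyl ether of 11
Conditions: Et3SiOTf, 2,6-lutidine, CH2Cl2, −78 to 0 °C
Reagents that add atoms: triethylsilyl trifluoromethanesulfonate CC[Si](CC)(CC)OS(=O)(=O)C(F)(F)F
Why: Silylation of the tertiary alcohol with a silyl triflate protects C-19 OH for the organometallic steps.

Step 10
Reactants: 12 triethylsilyl ether of 11
Product: 13 5-methylidene diene (C-13=C-14 exocyclic, C-15=C-16 in ring C)
Conditions: Ph3PCH3Br, KOtBu, toluene, 80 °C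
Reagents that add atoms: methyltriphenylphosphonium bromide C[P+](c1ccccc1)(c1ccccc1)c1ccccc1.[Br-]
Why: Wittig methylenation of the ketone, which has no α-hydrogen, introduces C-13.

Step 11
Reactants: 13 5-methylidene diene
Product: 15 primary alcohol (CH2OH at C-14; H-14 syn to H-18 and H-22), via B-alkyl-9-BBN adduct 14 (not isolated)
Conditions: 9-BBN, THF, 0 to 45 °C; then aq NaOH, H2O2, 0 °C to rt
Reagents that add atoms: 9-borabicyclo[3.3.1]nonane B1C2CCCC1CCC2 (stays only in 14); hydrogen peroxide OO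
Why: Anti-Markovnikov hydroboration–oxidation of the 1,1-disubstituted alkene of the diene from the convex face of the cis-fused bicycle (away from ring D) places H-14 on that face and sets C-14.

Step 12
Reactants: 15 primary alcohol
Product: 16 primary chloride (CH2Cl at C-14)
Conditions: PPh3, N-chlorosuccinimide, THF, 0 °C to rt
Reagents that add atoms: N-chlorosuccinimide O=C1CCC(=O)N1Cl
Why: Appel-type chlorination through the alkoxyphosphonium salt converts the primary alcohol without touching C-14.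

Step 13
Reactants: 17 N-methoxy-N-methylacetamide; 18 geranyl bromide
Product: 20 (4E)-N-methoxy-N,5,9-trimethyldeca-4,8-dienamide, via lithium enolate 19 (not isolated)
Conditions: LiN(iPr)2, THF, −78 °C; then 18, −78 to 0 °C
Reagents that add atoms: lithium diisopropylamide [Li+].CC(C)[N-]C(C)C (its lithium stays only in 19)
Why: SN2 alkylation of the amide enolate by the allylic bromide forms C-8–C-9 and keeps the E alkene geometry.

Step 14
Reactants: 20 (4E)-N-methoxy-N,5,9-trimethyldeca-4,8-dienamide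
Product: 21 (4S,5S,8S)-4,5:8,9-diepoxy-N-methoxy-N,5,9-trimethyldecanamide
Conditions: ent-Shi ketone (L-fructose-derived, 0.6 equiv), KHSO5, K2CO3, Bu4NHSO4, MeCN/CH2(OMe)2/aq Na2B4O7 buffer (pH 10.5), 0 °C
Reagents that add atoms: potassium peroxymonosulfate [K+].[O-]S(=O)(=O)OO
Why: Shi asymmetric epoxidation by the chiral dioxirane epoxidises both trisubstituted alkenes with catalyst control, setting C-3, C-6 and C-7 (all S).

Step 15
Reactants: 21 (4S,5S,8S)-4,5:8,9-diepoxy-N-methoxy-N,5,9-trimethyldecanamide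
Product: 23 (6S,7S,10S)-6,7:10,11-diepoxy-7,11-dimethyldodec-1-en-3-one, via tetrahedral magnesium chelate 22 (not isolated)
Conditions: CH2=CHMgBr, THF, −78 to −10 °C; inverse quench into cold aq NH4Cl
Reagents that add atoms: vinylmagnesium bromide C=C[Mg]Br (Mg and Br stay only in 22)
Why: Weinreb ketone synthesis; the stable chelate prevents over-addition and the trisubstituted epoxides do not react with the Grignard reagent at low temperature.

Step 16
Reactants: 16 primary chloride; 23 (6S,7S,10S)-6,7:10,11-diepoxy-7,11-dimethyldodec-1-en-3-one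
Product: 25 (Z)-trimethylsilyl enol ether (C-10 OSiMe3, C-10=C-11) carrying rings C/D and both epoxides, via alkylmagnesium chloride 24 (not isolated)
Conditions: Mg (activated by BrCH2CH2Br), THF, 60 °C; then CuBr·SMe2 (15 mol %), Me3SiCl, HMPA, 23, THF, −78 °C; Et3N
Reagents that add atoms: magnesium [Mg] (stays only in 24); chlorotrimethylsilane C[Si](C)(C)Cl
Why: Grignard formation, then copper-catalysed Me3SiCl-accelerated conjugate addition to the vinyl ketone forms C-12–C-13 and traps the regiodefined enolate as the (Z)-enol silane (from the s-cis enone).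

Step 17
Reactants: 25 (Z)-trimethylsilyl enol ether
Product: 26 ring A/B ketone (trans-fused oxepane–cyclohexanone; C-3 OSiMe3; C-10 ketone; C-11 side chain equatorial)
Conditions: Me3SiOTf (1.1 equiv), 2,6-di-tert-butyl-4-methylpyridine, CH2Cl2, −78 °C; then Et3N, aq NaHCO3
Reagents that add atoms: none
Why: Lewis-acid-promoted tandem oxa/carbacyclization (epoxide-opening cascade terminated by the enol silane, with silyl relay from the enol oxygen to O-3): the 6,7-epoxide oxygen opens the activated terminal epoxide at C-2, and the enol silane attacks C-6 of the bicyclic epoxonium ion with inversion through a chair, giving the trans A/B fusion with C-3 and C-7 retained and C-11 equatorial (C-11 is α to the ketone and can be equilibrated with DBU if needed).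

Step 18
Reactants: 26 ring A/B ketone
Product: 27 C-10 tertiary alcohol (bis-silyl ether of the target)
Conditions: CeCl3 (anhydrous), MeLi, THF, −78 °C
Reagents that add atoms: methyllithium [Li]C
Why: Organocerium 1,2-addition suppresses enolisation, and the methyl group enters equatorially, anti to the 1,3-diaxial C-6 methyl, giving the axial C-10 OH.

Step 19
Reactants: 27 C-10 tertiary alcohol (bis-silyl ether)
Product: 28 target CNP0183476.2
Conditions: Bu4NF, THF, 45 °C
Reagents that add atoms: none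
Why: Fluoride-mediated desilylation removes the Me3Si and Et3Si ethers without affecting any stereocentre or the trisubstituted alkene.

**Compound list**
1 | (S)-(+)-linalool, (3S)-3,7-dimethylocta-1,6-dien-3-ol | C=C[C@@](C)(O)CCC=C(C)C | starting material
2 | (S)-1-methylcyclopent-2-en-1-ol | C[C@]1(O)CCC=C1 | intermediate
3 | (1S,2R,3R)-2,3-epoxy-1-methylcyclopentan-1-ol (epoxide cis to OH) | C[C@]1(O)CC[C@H]2O[C@@H]12 | intermediate
4 | 2-[(1R,2R,3S)-2,3-dihydroxy-3-methylcyclopentyl]-2-methylpropanenitrile | C[C@]1(O)CC[C@H](C(C)(C)C#N)[C@H]1O | intermediate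
5 | 2-[(1R,3S)-3-hydroxy-3-methyl-2-oxocyclopentyl]-2-methylpropanenitrile | C[C@]1(O)CC[C@H](C(C)(C)C#N)C1=O | intermediate
6 | 2-[(1R,3S)-3-hydroxy-3-methyl-2-methylidenecyclopentyl]-2-methylpropanenitrile | C[C@]1(O)CC[C@H](C(C)(C)C#N)C1=C | intermediate
7 | B-alkyl-9-BBN adduct of 6 (drawn as the free alcohol; any O–B bond at the hydroxyl is cleaved by the aqueous base) | C[C@]1(O)CC[C@H](C(C)(C)C#N)[C@@H]1CB1C2CCCC1CCC2 | intermediate
8 | 2-[(1S,2S,3S)-3-hydroxy-3-methyl-2-(prop-2-en-1-yl)cyclopentyl]-2-methylpropanenitrile | C[C@]1(O)CC[C@H](C(C)(C)C#N)[C@@H]1CC=C | intermediate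
9 | N-H ketimine of 10 | C[C@]1(O)CC[C@H](C(C)(C)C(=N)C(C)=C)[C@@H]1CC=C | intermediate
10 | 2,4-dimethyl-4-[(1S,2S,3S)-3-hydroxy-3-methyl-2-(prop-2-en-1-yl)cyclopentyl]pent-1-en-3-one | C[C@]1(O)CC[C@H](C(C)(C)C(=O)C(C)=C)[C@@H]1CC=C | intermediate
11 | cis-fused 1-hydroxy-1,4,4,6-tetramethyl-2,3,3a,4,8,8a-hexahydroazulen-5(1H)-one (OH syn to H-3a and H-8a) | C[C@]1(O)CC[C@@H]2C(C)(C)C(=O)C(C)=CC[C@H]12 | intermediate
12 | triethylsilyl ether of 11 | C[C@]1(O[Si](CC)(CC)CC)CC[C@@H]2C(C)(C)C(=O)C(C)=CC[C@H]12 | intermediate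
13 | 5-methylidene diene from 12 | C[C@]1(O[Si](CC)(CC)CC)CC[C@@H]2C(C)(C)C(=C)C(C)=CC[C@H]12 | intermediate
14 | B-alkyl-9-BBN adduct of 13 | C[C@]1(O[Si](CC)(CC)CC)CC[C@@H]2C(C)(C)[C@H](CB3C4CCCC3CCC4)C(C)=CC[C@H]12 | intermediate
15 | primary alcohol, CH2OH at C-14, H-14 syn to H-18 and H-22 | C[C@]1(O[Si](CC)(CC)CC)CC[C@@H]2C(C)(C)[C@H](CO)C(C)=CC[C@H]12 | intermediate
16 | primary chloride, CH2Cl at C-14 | C[C@]1(O[Si](CC)(CC)CC)CC[C@@H]2C(C)(C)[C@H](CCl)C(C)=CC[C@H]12 | intermediate
17 | N-methoxy-N-methylacetamide | CC(=O)N(C)OC | starting material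
18 | geranyl bromide, (2E)-1-bromo-3,7-dimethylocta-2,6-diene | BrC/C=C(\C)CCC=C(C)C | starting material
19 | lithium enolate of 17 | C=C(O[Li])N(C)OC | intermediate
20 | (4E)-N-methoxy-N,5,9-trimethyldeca-4,8-dienamide | CON(C)C(=O)CC/C=C(\C)CCC=C(C)C | intermediate
21 | (4S,5S,8S)-4,5:8,9-diepoxy-N-methoxy-N,5,9-trimethyldecanamide | CON(C)C(=O)CC[C@@H]1O[C@@]1(C)CC[C@@H]1OC1(C)C | intermediate
22 | tetrahedral bromomagnesium chelate from 21 and CH2=CHMgBr | C=CC(O[Mg]Br)(N(C)OC)CC[C@@H]1O[C@@]1(C)CC[C@@H]1OC1(C)C | intermediate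
23 | (6S,7S,10S)-6,7:10,11-diepoxy-7,11-dimethyldodec-1-en-3-one | C=CC(=O)CC[C@@H]1O[C@@]1(C)CC[C@@H]1OC1(C)C | intermediate
24 | alkylmagnesium chloride from 16 | C[C@]1(O[Si](CC)(CC)CC)CC[C@@H]2C(C)(C)[C@H](C[Mg]Cl)C(C)=CC[C@H]12 | intermediate
25 | (Z)-trimethylsilyl enol ether, cascade substrate | C[C@]1(O[Si](CC)(CC)CC)CC[C@@H]2C(C)(C)[C@H](CC/C=C(\O[Si](C)(C)C)CC[C@@H]3O[C@@]3(C)CC[C@@H]3OC3(C)C)C(C)=CC[C@H]12 | intermediate
26 | ring A/B ketone (C-3 OSiMe3, C-19 OSiEt3, C-10 ketone) | C[C@]1(O[Si](CC)(CC)CC)CC[C@@H]2C(C)(C)[C@H](CC[C@H]3[C@]4(C)CC[C@H](O[Si](C)(C)C)C(C)(C)O[C@H]4CCC3=O)C(C)=CC[C@H]12 | intermediate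
27 | C-10 tertiary alcohol, bis-silyl ether of the target | C[C@]1(O[Si](CC)(CC)CC)CC[C@@H]2C(C)(C)[C@H](CC[C@H]3[C@]4(C)CC[C@H](O[Si](C)(C)C)C(C)(C)O[C@H]4CC[C@@]3(C)O)C(C)=CC[C@H]12 | intermediate
28 | CNP0183476.2 | CC1=CC[C@H]2[C@H](CC[C@]2(C)O)C(C)(C)[C@@H]1CC[C@H]1[C@]2(C)CC[C@H](O)C(C)(C)O[C@H]2CC[C@@]1(C)O | target

**Totals and risks**
Total step count: 19. Longest linear sequence: 16 steps (steps 1–12, then 16–19); the diepoxy vinyl ketone takes 3 steps (13–15).

The three steps most likely to fail are 17, 11 and 3.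

Step 17 (cascade on the fully loaded substrate): the fallback sets out from 23 and comes back at 26. Compound 23 is treated with PhSSiMe3 and catalytic Bu4NF to give the (Z)-β-(phenylthio) trimethylsilyl enol ether F1, a small substrate close to the known type. The same Me3SiOTf/2,6-di-tert-butyl-4-methylpyridine cascade then gives the ring A/B ketone carrying CH2SPh at C-11 F2. mCPBA at −78 °C gives the sulfoxide F3, and thermal syn-elimination (toluene, 90 °C) gives the exocyclic α-methylene ketone F4. CuBr·SMe2-catalysed conjugate addition of 24 to F4, protonation and DBU equilibration at C-11 deliver 26. The fragment union then follows ring formation instead of preceding it.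

Step 11 (facial selectivity at C-14): the fallback sets out from 12 and comes back at 15. Wittig reaction of 12 with Ph3P=CHOMe gives the methyl dienol ether F5. Hydrolysis on oxalic-acid-treated wet silica (α-protonation, then equilibration of the epimerisable centre toward the 1,3-cis arrangement with the ring D bond) gives the β,γ-unsaturated aldehyde F6. NaBH4 reduces F6 to 15. C-14 is then set under thermodynamic control instead of by reagent approach.

Step 3 (hindered tertiary carbanion on the epoxy alcohol): the fallback sets out from 3 and comes back at 4. Unhindered LiCH2CN opens 3 to the cyanomethyl diol F7. 2,2-Dimethoxypropane/PPTS gives the acetonide F8. Two rounds of LiN(iPr)2/MeI give the gem-dimethyl nitrile acetonide F9, and aqueous AcOH returns 4. The quaternary carbon is thus built after, not during, the epoxide opening.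

**Further compounds**
F1 | step 17 | (Z)-β-(phenylthio) trimethylsilyl enol ether of the diepoxy ketone | c1ccccc1SC/C=C(\O[Si](C)(C)C)CC[C@@H]1O[C@@]1(C)CC[C@@H]1OC1(C)C
F2 | step 17 | ring A/B ketone carrying CH2SPh at C-11 | c1ccccc1SC[C@H]1[C@]2(C)CC[C@H](O[Si](C)(C)C)C(C)(C)O[C@H]2CCC1=O
F3 | step 17 | sulfoxide of F2 | O=S(c1ccccc1)C[C@H]1[C@]2(C)CC[C@H](O[Si](C)(C)C)C(C)(C)O[C@H]2CCC1=O
F4 | step 17 | exocyclic α-methylene ring A/B ketone | C=C1[C@]2(C)CC[C@H](O[Si](C)(C)C)C(C)(C)O[C@H]2CCC1=O
F5 | step 11 | methyl dienol ether from 12 | C[C@]1(O[Si](CC)(CC)CC)CC[C@@H]2C(C)(C)C(=COC)C(C)=CC[C@H]12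
F6 | step 11 | β,γ-unsaturated aldehyde (CHO at C-14) | C[C@]1(O[Si](CC)(CC)CC)CC[C@@H]2C(C)(C)[C@H](C=O)C(C)=CC[C@H]12
F7 | step 3 | cyanomethyl diol | C[C@]1(O)CC[C@H](CC#N)[C@H]1O
F8 | step 3 | acetonide of F7 | C[C@]12CC[C@H](CC#N)[C@H]1OC(C)(C)O2
F9 | step 3 | gem-dimethyl nitrile acetonide | C[C@]12CC[C@H](C(C)(C)C#N)[C@H]1OC(C)(C)O2
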